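## Retrosynthetic overview

1. Target 18 ⇒ propanoate 17 of α-hydroxy ester 16 by Dieckmann condensation; the tetronic acid ring is closed last.
2. 16 ⇒ methyl (R)-glycidate 13 (bought, the only stereocentre) + (Z)-iodotriene 12; the C–C bond comes from CuI-catalysed opening of the epoxide at C3 by the alkenyl Grignard.
3. 12 ⇒ aldehyde 8 by three olefinations: stabilised Wittig (E), formyl-olefination (E), α-iodoethylidene Wittig (Z).
4. 8 ⇒ 3-substituted furan 4 + 3-(bromomethyl)furan 5 (outer furan bought) by C5-selective C–H borylation and Suzuki coupling.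
5. Key step: the central furan of 4 ⇒ 4-phenyloxazole 1 + methyl pent-4-ynoate 2 by Diels–Alder/retro-Diels–Alder. Ring order: central furan formed first, outer furan attached, tetronic acid formed last.

Assumption: 1, 2, 5, 13 and every reagent named under Conditions are bought; methyl (R)-glycidate 13 (made from L-serine) is the only chiral material used.

## Route

Step 1
Reactants: 1 4-phenyloxazole; 2 methyl pent-4-ynoate
Product: 4 methyl 3-(furan-3-yl)propanoate, via oxazole–alkyne cycloadduct 3 (not isolated)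
Conditions: neat, 2 (2 equiv), sealed tube, 210 °C, 18 h
Reagents that add atoms: none
Why: Diels–Alder addition of the alkyne across C2/C5 of the oxazole followed by retro-Diels–Alder loss of benzonitrile forms the central furan ring, and because both oxazole termini carry hydrogen either adduct regioisomer gives the same 3-substituted furan.

Step 2
Reactants: 4 methyl 3-(furan-3-yl)propanoate; 5 3-(bromomethyl)furan
Product: 7 methyl 3-[5-(furan-3-ylmethyl)furan-3-yl]propanoate, via furyl pinacol boronate 6 (not isolated)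
Conditions: [Ir(OMe)(cod)]2 (1.5 mol%), dtbpy (3 mol%), B2pin2 (0.55 equiv), hexane, 25 °C; evaporate; then 5 (1.1 equiv), PdCl2(dppf) (3 mol%), K2CO3 (3 equiv), THF/H2O 9:1, 60 °C
Reagents that add atoms: none
Why: Sterically governed iridium-catalysed C–H borylation takes the α-position remote from the side chain (C5), and Suzuki–Miyaura coupling of the boronate with the benzylic-type bromide fixes the 2,4-substitution pattern of the central furan.

Step 3
Reactants: 7 methyl 3-[5-(furan-3-ylmethyl)furan-3-yl]propanoate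
Product: 8 3-[5-(furan-3-ylmethyl)furan-3-yl]propanal
Conditions: i-Bu2AlH (1.1 equiv), CH2Cl2, −78 °C, 1 h; MeOH, then aq KNaC4H4O6
Reagents that add atoms: none
Why: Low-temperature hydride reduction of the ester stops at the aluminium hemiacetal, which releases the aldehyde only on work-up, and the furans are inert.

Step 4
Reactants: 8 3-[5-(furan-3-ylmethyl)furan-3-yl]propanal
Product: 9 (2E)-5-[5-(furan-3-ylmethyl)furan-3-yl]-2-methylpent-2-enal
Conditions: Ph3P=C(CH3)CHO (1.3 equiv), toluene, 90 °C, 16 h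
Reagents that add atoms: 2-(triphenylphosphoranylidene)propanal, CC(C=O)=P(c1ccccc1)(c1ccccc1)c1ccccc1
Why: Wittig olefination with a stabilised formyl ylide gives the (E)-trisubstituted enal, which becomes the 6E double bond of the target.

Step 5
Reactants: 9 (2E)-5-[5-(furan-3-ylmethyl)furan-3-yl]-2-methylpent-2-enal
Product: 11 (2E,4E)-7-[5-(furan-3-ylmethyl)furan-3-yl]-4-methylhepta-2,4-dienal, via N-cyclohexyl dienimine 10 (not isolated)
Conditions: (EtO)2P(O)CH=CHNH(c-C6H11) (1.3 equiv), NaH (1.3 equiv), THF, 0 → 25 °C; then aq oxalic acid, toluene, 25 °C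
Reagents that add atoms: diethyl [(E)-2-(cyclohexylamino)ethenyl]phosphonate, CCOP(=O)(OCC)/C=C/NC1CCCCC1; water, O
Why: Horner–Wadsworth–Emmons formyl-olefination with the metalated enamine phosphonate gives the (E)-unsaturated imine, and its mild hydrolysis releases the dienal with the new disubstituted double bond E (4E of the target).

Step 6
Reactants: 11 (2E,4E)-7-[5-(furan-3-ylmethyl)furan-3-yl]-4-methylhepta-2,4-dienal
Product: 12 2-(furan-3-ylmethyl)-4-[(3E,5E,7Z)-8-iodo-4-methylnona-3,5,7-trien-1-yl]furan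
Conditions: [Ph3PCH2CH3]I (1.6 equiv), n-BuLi (1.55 equiv), THF, 25 °C; I2 (1.5 equiv), −78 °C; NaN(SiMe3)2 (1.45 equiv), −78 → −20 °C; then 11, −78 → −20 °C
Reagents that add atoms: ethyltriphenylphosphonium iodide, CC[P+](c1ccccc1)(c1ccccc1)c1ccccc1.[I-]; iodine, II
Why: Stork–Zhao-type Wittig olefination with the non-stabilised α-iodo ylide goes through the kinetically favoured cis-oxaphosphetane and places iodine cis to the dienyl chain, which is the (Z)-trisubstituted geometry needed for the 2Z double bond.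

Step 7
Reactants: 12 2-(furan-3-ylmethyl)-4-[(3E,5E,7Z)-8-iodo-4-methylnona-3,5,7-trien-1-yl]furan; 13 methyl (2R)-oxirane-2-carboxylate
Product: 16 methyl (2R,4Z,6E,8E)-11-[5-(furan-3-ylmethyl)furan-3-yl]-2-hydroxy-4,8-dimethylundeca-4,6,8-trienoate, via trienyllithium 14 (not isolated), via trienylmagnesium bromide 15 (not isolated)
Conditions: t-BuLi (2.05 equiv), Et2O, −78 °C; MgBr2·OEt2 (1.1 equiv), −78 → −40 °C; CuI (10 mol%), 13 (1.5 equiv), THF, −40 → −20 °C; aq NH4Cl
Reagents that add atoms: none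
Why: Iodine–lithium exchange and transmetalation keep the alkene geometry, and the copper-catalysed Grignard opens the epoxide by SN2 attack at the unsubstituted C3, so the bought stereocentre is untouched and becomes (R)-C2 of the α-hydroxy ester.

Step 8
Reactants: 16 methyl (2R,4Z,6E,8E)-11-[5-(furan-3-ylmethyl)furan-3-yl]-2-hydroxy-4,8-dimethylundeca-4,6,8-trienoate
Product: 17 methyl (2R,4Z,6E,8E)-11-[5-(furan-3-ylmethyl)furan-3-yl]-4,8-dimethyl-2-(propanoyloxy)undeca-4,6,8-trienoate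
Conditions: (EtCO)2O (1.5 equiv), Et3N (2 equiv), DMAP (10 mol%), CH2Cl2, 0 → 25 °C
Reagents that add atoms: propanoic anhydride, CCC(=O)OC(=O)CC
Why: DMAP-catalysed O-acylation of the secondary alcohol breaks no bond at the stereocentre.

Step 9
Reactants: 17 methyl (2R,4Z,6E,8E)-11-[5-(furan-3-ylmethyl)furan-3-yl]-4,8-dimethyl-2-(propanoyloxy)undeca-4,6,8-trienoate
Product: 18 (5R)-5-{(2Z,4E,6E)-9-[5-(furan-3-ylmethyl)furan-3-yl]-2,6-dimethylnona-2,4,6-trien-1-yl}-4-hydroxy-3-methylfuran-2(5H)-one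
Conditions: LiN(SiMe3)2 (2.3 equiv), THF, −78 → 0 °C; then 1 M HCl to pH 2
Reagents that add atoms: none
Why: Dieckmann (intramolecular Claisen) condensation of the propanoate enolate onto the methyl ester closes the tetronic acid ring, and the C5 stereocentre stays (R) because the kinetic enolate forms at the propanoyl CH2 and the product is held as its tetronate anion until acidification.

## Compound list

1 | 4-phenyloxazole | c1ccc(-c2cocn2)cc1 | starting material
2 | methyl pent-4-ynoate | COC(=O)CCC#C | starting material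
3 | methyl 3-(3-phenyl-7-oxa-2-azabicyclo[2.2.1]hepta-2,5-dien-5-yl)propanoate (racemic; the 6-yl regioisomer gives the same furan) | COC(=O)CCC1=CC2N=C(c3ccccc3)C1O2 | intermediate
4 | methyl 3-(furan-3-yl)propanoate | COC(=O)CCc1ccoc1 | intermediate
5 | 3-(bromomethyl)furan | BrCc1ccoc1 | starting material
6 | methyl 3-[5-(4,4,5,5-tetramethyl-1,3,2-dioxaborolan-2-yl)furan-3-yl]propanoate | COC(=O)CCc1coc(B2OC(C)(C)C(C)(C)O2)c1 | intermediate
7 | methyl 3-[5-(furan-3-ylmethyl)furan-3-yl]propanoate | COC(=O)CCc1coc(Cc2ccoc2)c1 | intermediate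
8 | 3-[5-(furan-3-ylmethyl)furan-3-yl]propanal | O=CCCc1coc(Cc2ccoc2)c1 | intermediate
9 | (2E)-5-[5-(furan-3-ylmethyl)furan-3-yl]-2-methylpent-2-enal | O=C/C(C)=C/CCc1coc(Cc2ccoc2)c1 | intermediate
10 | (2E,4E)-N-cyclohexyl-7-[5-(furan-3-ylmethyl)furan-3-yl]-4-methylhepta-2,4-dien-1-imine | C(/C=C/C(C)=C/CCc1coc(Cc2ccoc2)c1)=NC1CCCCC1 | intermediate
11 | (2E,4E)-7-[5-(furan-3-ylmethyl)furan-3-yl]-4-methylhepta-2,4-dienal | O=C/C=C/C(C)=C/CCc1coc(Cc2ccoc2)c1 | intermediate
12 | 2-(furan-3-ylmethyl)-4-[(3E,5E,7Z)-8-iodo-4-methylnona-3,5,7-trien-1-yl]furan | I\C(C)=C/C=C/C(C)=C/CCc1coc(Cc2ccoc2)c1 | intermediate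
13 | methyl (2R)-oxirane-2-carboxylate (methyl (R)-glycidate) | COC(=O)[C@H]1CO1 | starting material
14 | {(2E,4E,6E)-9-[5-(furan-3-ylmethyl)furan-3-yl]-6-methylnona-2,4,6-trien-2-yl}lithium (Li cis to C4 as iodine was; 2E only because carbon outranks lithium) | [Li]\C(C)=C/C=C/C(C)=C/CCc1coc(Cc2ccoc2)c1 | intermediate
15 | bromo{(2Z,4E,6E)-9-[5-(furan-3-ylmethyl)furan-3-yl]-6-methylnona-2,4,6-trien-2-yl}magnesium | Br[Mg]\C(C)=C/C=C/C(C)=C/CCc1coc(Cc2ccoc2)c1 | intermediate
16 | methyl (2R,4Z,6E,8E)-11-[5-(furan-3-ylmethyl)furan-3-yl]-2-hydroxy-4,8-dimethylundeca-4,6,8-trienoate | COC(=O)[C@H](O)C\C(C)=C/C=C/C(C)=C/CCc1coc(Cc2ccoc2)c1 | intermediate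
17 | methyl (2R,4Z,6E,8E)-11-[5-(furan-3-ylmethyl)furan-3-yl]-4,8-dimethyl-2-(propanoyloxy)undeca-4,6,8-trienoate | COC(=O)[C@H](OC(=O)CC)C\C(C)=C/C=C/C(C)=C/CCc1coc(Cc2ccoc2)c1 | intermediate
18 | (5R)-5-{(2Z,4E,6E)-9-[5-(furan-3-ylmethyl)furan-3-yl]-2,6-dimethylnona-2,4,6-trien-1-yl}-4-hydroxy-3-methylfuran-2(5H)-one | CC1=C(O)[C@@H](C\C(C)=C/C=C/C(C)=C/CCc2coc(Cc3ccoc3)c2)OC1=O | target

## Step count and risks

Total: 9 steps. Longest linear sequence: 9 steps (1 and 2 → 18); the route is fully linear.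

Steps most likely to fail:

Step 2 (C5 versus C2 selectivity of the borylation; protodeboronation of 6). Fallback: buy the 2,4-pattern and let the same oxazole cycloaddition form the outer furan instead. It sets out from 1 and comes back at 7. Ethynylmagnesium bromide adds to commercial 4-bromofuran-2-carbaldehyde to give 1-(4-bromofuran-2-yl)prop-2-yn-1-ol F1. Ionic deoxygenation (Et3SiH, BF3·OEt2, CH2Cl2, −78 °C) gives 4-bromo-2-(prop-2-yn-1-yl)furan F2. Heating F2 with 1 (210 °C) gives, through the bicyclic cycloadduct 4-bromo-2-[(3-phenyl-7-oxa-2-azabicyclo[2.2.1]hepta-2,5-dien-5-yl)methyl]furan F3, the bromide 4-bromo-2-(furan-3-ylmethyl)furan F4. Negishi coupling of F4 with bromo(3-methoxy-3-oxopropyl)zinc F5 (from methyl 3-bromopropanoate and zinc dust; Pd(OAc)2/SPhos, THF) gives 7.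

Step 6 (Z/E ratio and yield of the α-iodo Wittig reaction on a conjugated dienal). Fallback: set the geometry by a stereospecific cross-coupling instead of a kinetic Wittig reaction. It sets out from 11 and comes back at 14. CBr4/PPh3 (Et3N, CH2Cl2, 0 °C) converts 11 into 4-[(3E,5E)-8,8-dibromo-4-methylocta-3,5,7-trien-1-yl]-2-(furan-3-ylmethyl)furan F6. Palladium-catalysed mono-methylation with MeZnCl (PdCl2(DPEphos), THF, 0 °C) replaces only the bromine trans to the chain and gives 4-[(3E,5E,7Z)-8-bromo-4-methylnona-3,5,7-trien-1-yl]-2-(furan-3-ylmethyl)furan F7. Bromine–lithium exchange of F7 (t-BuLi, 2 equiv, Et2O, −78 °C) gives 14, and step 7 continues unchanged.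

Step 7 (stability of the trienyl organometallic; epoxide opening versus addition to the ester). Fallback: open the epoxide first with a small (Z)-alkenyl Grignard and close the triene last by an E-selective Wittig reaction with 9. It sets out from 13 and comes back at 16. But-2-yn-1-ol is hydroaluminated (NaAlH2(OCH2CH2OMe)2, THF) and iodinated to (2Z)-3-iodobut-2-en-1-ol F8, which is silylated (t-BuMe2SiCl, imidazole) to tert-butyl{[(2Z)-3-iodobut-2-en-1-yl]oxy}dimethylsilane F9. Exchange with i-PrMgCl·LiCl gives chloro{(2Z)-4-[(tert-butyldimethylsilyl)oxy]but-2-en-2-yl}magnesium F10, which opens 13 (CuI 10 mol%, −40 °C) to methyl (2R,4Z)-6-[(tert-butyldimethylsilyl)oxy]-2-hydroxy-4-methylhex-4-enoate F11. HF·pyridine gives methyl (2R,4Z)-2,6-dihydroxy-4-methylhex-4-enoate F12, CBr4/PPh3 (−20 °C) gives methyl (2R,4Z)-6-bromo-2-hydroxy-4-methylhex-4-enoate F13, and PBu3 gives tributyl[(2Z,5R)-5-hydroxy-6-methoxy-3-methyl-6-oxohex-2-en-1-yl]phosphonium bromide F14. LiN(SiMe3)2 (2 equiv) gives lithium (2R,4Z)-1-methoxy-4-methyl-1-oxo-6-(tributyl-λ5-phosphanylidene)hex-4-en-2-olate F15, whose Wittig reaction with 9 gives 16.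

## Further compounds

F1 | step 2 | 1-(4-bromofuran-2-yl)prop-2-yn-1-ol (racemic) | OC(C#C)c1cc(Br)co1
F2 | step 2 | 4-bromo-2-(prop-2-yn-1-yl)furan | C#CCc1cc(Br)co1
F3 | step 2 | 4-bromo-2-[(3-phenyl-7-oxa-2-azabicyclo[2.2.1]hepta-2,5-dien-5-yl)methyl]furan (racemic, not isolated) | Brc1coc(CC2=CC3N=C(c4ccccc4)C2O3)c1
F4 | step 2 | 4-bromo-2-(furan-3-ylmethyl)furan | Brc1coc(Cc2ccoc2)c1
F5 | step 2 | bromo(3-methoxy-3-oxopropyl)zinc | COC(=O)CC[Zn]Br
F6 | step 6 | 4-[(3E,5E)-8,8-dibromo-4-methylocta-3,5,7-trien-1-yl]-2-(furan-3-ylmethyl)furan | BrC(Br)=C/C=C/C(C)=C/CCc1coc(Cc2ccoc2)c1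
F7 | step 6 | 4-[(3E,5E,7Z)-8-bromo-4-methylnona-3,5,7-trien-1-yl]-2-(furan-3-ylmethyl)furan | Br\C(C)=C/C=C/C(C)=C/CCc1coc(Cc2ccoc2)c1
F8 | step 7 | (2Z)-3-iodobut-2-en-1-ol | C/C(I)=C/CO
F9 | step 7 | tert-butyl{[(2Z)-3-iodobut-2-en-1-yl]oxy}dimethylsilane | C/C(I)=C/CO[Si](C)(C)C(C)(C)C
F10 | step 7 | chloro{(2Z)-4-[(tert-butyldimethylsilyl)oxy]but-2-en-2-yl}magnesium | Cl[Mg]\C(C)=C/CO[Si](C)(C)C(C)(C)C
F11 | step 7 | methyl (2R,4Z)-6-[(tert-butyldimethylsilyl)oxy]-2-hydroxy-4-methylhex-4-enoate | COC(=O)[C@H](O)C\C(C)=C/CO[Si](C)(C)C(C)(C)C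
F12 | step 7 | methyl (2R,4Z)-2,6-dihydroxy-4-methylhex-4-enoate | COC(=O)[C@H](O)C\C(C)=C/CO
F13 | step 7 | methyl (2R,4Z)-6-bromo-2-hydroxy-4-methylhex-4-enoate | COC(=O)[C@H](O)C\C(C)=C/CBr
F14 | step 7 | tributyl[(2Z,5R)-5-hydroxy-6-methoxy-3-methyl-6-oxohex-2-en-1-yl]phosphonium bromide | COC(=O)[C@H](O)C\C(C)=C/C[P+](CCCC)(CCCC)CCCC.[Br-]
F15 | step 7 | lithium (2R,4Z)-1-methoxy-4-methyl-1-oxo-6-(tributyl-λ5-phosphanylidene)hex-4-en-2-olate | COC(=O)[C@H]([O-])C\C(C)=C/C=P(CCCC)(CCCC)CCCC.[Li+]
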